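**Plan**

- **Cuts:** the C3=C4 alkene is traced back to loss of a C4–O group and the C8 hydroxyl to a C8–Si bond. Ring B is then cut at C4a–C8a, C5–C6 and C7–C8 into three alkynes.
- **Enabling feature:** ring B is a pentasubstituted benzene whose neighbouring carbons C8a and C4a are already bridged by O1–C2–C3–C4 of the pyran ring. Alkynes C8≡C8a (an alkynyl ether) and C4a≡C5 (prenyl-capped) can therefore share that tether, while C6≡C7 is a terminal alkyne carrying the three-carbon linker and ring A.
- **Oxidation level and C8 handle:** the tether is used saturated at C3–C4 with oxygen on C4, because O1–C2–C3=C4 on an alkynyl ether is an allyl alkynyl ether and would undergo a [3,3] shift far below room temperature. C8 carries a pentamethyldisiloxanyl group, which gives a stable alkynyl ether (an O–C≡C–B unit would protodeboronate easily), steers the regiochemistry by its bulk and is oxidisable to the phenol.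
- **Forward order:** ring A comes from 2,4-dihydroxybenzaldehyde, with an aromatic Claisen rearrangement for the 1,1-dimethylallyl group and Grignard addition plus deoxygenation for the pentynyl chain. The diyne is joined from 3-methylbutane-1,3-diol, prenyl bromide, ethynylmagnesium bromide and trichloroethylene. Ring B and the pyran ring then arise together, and C–Si oxidation and one acid step finish the synthesis.
- **Stereochemistry:** the target has none. The two transient carbinol centres are racemic and are erased.

Key step: step 14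

Remark: chromene numbering (O1, C2–C8a) is used for these atoms in all precursors, and the silylated bromobutyne, ethynylmagnesium bromide, the diol, chloropentamethyldisiloxane and Cp*RuCl(cod) are taken as commercial.

**Route**

Step 1
Reactants: 1 2,4-dihydroxybenzaldehyde; 2 prenyl bromide (1-bromo-3-methylbut-2-ene)
Product: 3 2-hydroxy-4-[(3-methylbut-2-en-1-yl)oxy]benzaldehyde
Conditions: K2CO3 (1.1 equiv), acetone, reflux
Reagents that add atoms: none
Why: Williamson ether synthesis in which the 2-hydroxyl is locked in a hydrogen bond to the aldehyde, so the weak base ionises and alkylates only the 4-hydroxyl.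

Step 2
Reactants: 3 2-hydroxy-4-[(3-methylbut-2-en-1-yl)oxy]benzaldehyde
Product: 4 2-(methoxymethoxy)-4-[(3-methylbut-2-en-1-yl)oxy]benzaldehyde
Conditions: NaH, MOMCl, DMF, 0 °C to rt
Reagents that add atoms: chloromethyl methyl ether, COCCl
Why: MOM protection (O-alkylation of the sodium phenoxide) masks the chelated 2-hydroxyl and removes the bond fixation that would steer the coming rearrangement to C3 of the ring.

Step 3
Reactants: 4 2-(methoxymethoxy)-4-[(3-methylbut-2-en-1-yl)oxy]benzaldehyde
Product: 6 4-hydroxy-2-(methoxymethoxy)-5-(2-methylbut-3-en-2-yl)benzaldehyde, via ortho-dienone 5 (not isolated)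
Conditions: PhNEt2, 195 °C, sealed tube, argon
Reagents that add atoms: none
Why: Aromatic Claisen rearrangement ([3,3] shift, then tautomerisation of 5) inverts the allyl unit so that its tertiary carbon bonds to the ring; it goes to C5 because C3 lies between two oxygen substituents, and the basic solvent suppresses acid-induced cyclisation of the new phenol onto the alkene.

Step 4
Reactants: 6 4-hydroxy-2-(methoxymethoxy)-5-(2-methylbut-3-en-2-yl)benzaldehyde
Product: 7 2,4-bis(methoxymethoxy)-5-(2-methylbut-3-en-2-yl)benzaldehyde
Conditions: NaH, MOMCl, DMF, 0 °C to rt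
Reagents that add atoms: chloromethyl methyl ether, COCCl
Why: MOM protection of the hindered but acidic 4-hydroxyl through its sodium salt, with no other group in 6 responding to the base or the chloromethyl ether.

Step 5
Reactants: 7 2,4-bis(methoxymethoxy)-5-(2-methylbut-3-en-2-yl)benzaldehyde; 8 (4-bromobut-1-yn-1-yl)trimethylsilane
Product: 10 1-[2,4-bis(methoxymethoxy)-5-(2-methylbut-3-en-2-yl)phenyl]-5-(trimethylsilyl)pent-4-yn-1-ol (racemic), via Grignard reagent 9 (not isolated)
Conditions: 8, Mg, THF, 40 °C; then 7, 0 °C; H2O quench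
Reagents that add atoms: none
Why: Grignard addition to the aldehyde gives the racemic benzylic alcohol, whose centre is removed in step 6, while the C-silyl group keeps the alkyne terminus non-acidic.

Step 6
Reactants: 10 1-[2,4-bis(methoxymethoxy)-5-(2-methylbut-3-en-2-yl)phenyl]-5-(trimethylsilyl)pent-4-yn-1-ol
Product: 11 {5-[2,4-bis(methoxymethoxy)-5-(2-methylbut-3-en-2-yl)phenyl]pent-1-yn-1-yl}trimethylsilane
Conditions: Et3SiH (3 equiv), CF3CO2H (2 equiv), CH2Cl2, −40 °C, short contact
Reagents that add atoms: none
Why: Ionic hydrogenation, in which the 2,4-dialkoxybenzylic alcohol ionises at low temperature well before the aryl MOM acetals, the silylalkyne or the monosubstituted alkene respond to the acid, and the cation is trapped by hydride from the silane.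

Step 7
Reactants: 11 {5-[2,4-bis(methoxymethoxy)-5-(2-methylbut-3-en-2-yl)phenyl]pent-1-yn-1-yl}trimethylsilane
Product: 12 1,5-bis(methoxymethoxy)-2-(2-methylbut-3-en-2-yl)-4-(pent-4-yn-1-yl)benzene
Conditions: K2CO3 (0.2 equiv), MeOH, rt
Reagents that add atoms: none
Why: Base-catalysed methanolysis of the alkynyl C–Si bond (protiodesilylation) frees the terminal alkyne and touches no other group.

Step 8
Reactants: 13 ethynylmagnesium bromide; 2 prenyl bromide
Product: 14 5-methylhex-4-en-1-yne
Conditions: CuCl (5 mol %), 13 (1.5 equiv), THF, 0 to 40 °C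
Reagents that add atoms: none
Why: Copper-catalysed allylic substitution of an alkynyl Grignard reagent takes place at the primary carbon of prenyl bromide (SN2) to give the skipped enyne, and the excess of 13 limits double alkylation.

Step 9
Reactants: 15 3-methylbutane-1,3-diol
Product: 16 3-hydroxy-3-methylbutanal
Conditions: IBX (1.3 equiv), EtOAc, 75 °C; filter, use at once
Reagents that add atoms: none
Why: IBX oxidation of the primary alcohol under neutral conditions leaves the tertiary alcohol untouched, and filtration gives a solution of the sensitive β-hydroxy aldehyde.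

Step 10
Reactants: 14 5-methylhex-4-en-1-yne; 16 3-hydroxy-3-methylbutanal
Product: 18 2,9-dimethyldec-8-en-5-yne-2,4-diol (racemic), via lithium acetylide 17 (not isolated)
Conditions: 14 (2.2 equiv), n-BuLi (2.1 equiv), THF, −78 °C; then 16, −78 to −20 °C; H2O quench
Reagents that add atoms: none
Why: 1,2-Addition of a lithium acetylide to the aldehyde forms C4–C4a; one equivalent is spent on the hydroxyl proton, the low temperature holds back retro-aldol cleavage, and the new C4 centre is racemic and later erased.

Step 11
Reactants: 18 2,9-dimethyldec-8-en-5-yne-2,4-diol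
Product: 19 4-(methoxymethoxy)-2,9-dimethyldec-8-en-5-yn-2-ol (racemic)
Conditions: MOMCl (1.2 equiv), i-Pr2NEt, CH2Cl2, 0 °C to rt
Reagents that add atoms: chloromethyl methyl ether, COCCl
Why: Selective MOM protection of the secondary propargylic hydroxyl, which reacts much faster than the tertiary one; an acetal is chosen over a silyl ether because it cannot migrate to the alkoxide made in step 12.

Step 12
Reactants: 19 4-(methoxymethoxy)-2,9-dimethyldec-8-en-5-yn-2-ol; 20 trichloroethylene
Product: 23 9-{[(E)-1,2-dichloroethenyl]oxy}-7-(methoxymethoxy)-2,9-dimethyldec-2-en-5-yne, via potassium alkoxide 21 (not isolated), via dichloroacetylene 22 (not isolated)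
Conditions: KH (1.2 equiv), THF, 0 °C; then 20 (1.2 equiv), −40 °C to rt
Reagents that add atoms: none
Why: First half of the trichloroethylene route to alkynyl ethers, known also for hindered alkoxides, in which base converts 20 into 22 and alkoxide 21 adds to it in anti fashion to give the E dichlorovinyl ether.

Step 13
Reactants: 23 9-{[(E)-1,2-dichloroethenyl]oxy}-7-(methoxymethoxy)-2,9-dimethyldec-2-en-5-yne
Product: 26 1-({[4-(methoxymethoxy)-2,9-dimethyldec-8-en-5-yn-2-yl]oxy}ethynyl)-1,1,3,3,3-pentamethyldisiloxane, via chloroalkynyl ether 24 (not isolated), via lithium alkoxyacetylide 25 (not isolated)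
Conditions: n-BuLi (2.1 equiv), THF, −78 to −40 °C; then ClSiMe2OSiMe3, −78 to 0 °C; Et3N-deactivated silica, store cold
Reagents that add atoms: chloropentamethyldisiloxane, C[Si](C)(C)O[Si](C)(C)Cl
Why: Second half of the same alkynyl ether synthesis, in which n-BuLi eliminates HCl to 24 and exchanges the remaining chlorine for lithium, and acetylide 25 is C-silylated by the chlorosilane; at −78 °C these events are faster than deprotonation of the skipped-enyne CH2.

Step 14
Reactants: 26 1-({[4-(methoxymethoxy)-2,9-dimethyldec-8-en-5-yn-2-yl]oxy}ethynyl)-1,1,3,3,3-pentamethyldisiloxane; 12 1,5-bis(methoxymethoxy)-2-(2-methylbut-3-en-2-yl)-4-(pent-4-yn-1-yl)benzene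
Product: 27 1-[6-{3-[2,4-bis(methoxymethoxy)-5-(2-methylbut-3-en-2-yl)phenyl]propyl}-4-(methoxymethoxy)-2,2-dimethyl-5-(3-methylbut-2-en-1-yl)-3,4-dihydro-2H-chromen-8-yl]-1,1,3,3,3-pentamethyldisiloxane (racemic at C4)
Conditions: Cp*RuCl(cod) (10 mol %), 12 (1.3 equiv), ClCH2CH2Cl, 25 °C, 26 added over 2 h
Reagents that add atoms: none
Why: Proposed new method: oxidative cyclisation of the two tethered alkynes of 26 on the Cp*RuCl fragment should give a ruthenacycle that already holds the C4a–C8a bond, and insertion of the terminal alkyne of 12 followed by reductive elimination should form C5–C6 and C7–C8 and release the arene. The closest known reaction type is the Cp*RuCl(cod)-catalysed [2+2+2] cyclotrimerisation of 1,6- and 1,7-diynes with terminal alkynes, known also for diyne termini capped by silyl, boryl or halogen groups, whereas a silyl-capped alkynyl ether as diyne terminus has not been shown. The dihydropyran ring closes in the metallacycle-forming step as a six-membered ring through C4a–C8a bond formation across the O1–C2–C3–C4 tether, helped by the gem-dimethyl group at C2, and ring B closes as the six-membered carbocycle in the final reductive elimination. No stereocentre is created, and the racemic C4 centre is a spectator that is erased in step 16. Regioselectivity requires the CH end of 12 to bond to C8, which the bulky disiloxanyl group on C8 (against a mere CH2 on C5) should enforce in line with the meta preference of this catalyst. Chemoselectivity for alkynes over the trisubstituted prenyl and the neopentyl-type vinyl alkenes rests on their poor binding to the crowded metal, the acid-free medium at 25 °C keeps the tertiary alkynyl ether from retro-ene loss of a ketene, and the saturated C3–C4 unit removes the [3,3] pathway.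

Step 15
Reactants: 27 the C8 disiloxanyl chroman from step 14
Product: 28 6-{3-[2,4-bis(methoxymethoxy)-5-(2-methylbut-3-en-2-yl)phenyl]propyl}-4-(methoxymethoxy)-2,2-dimethyl-5-(3-methylbut-2-en-1-yl)-3,4-dihydro-2H-chromen-8-ol (racemic at C4)
Conditions: 30% aq H2O2, KF, KHCO3, THF–MeOH, 25 to 40 °C
Reagents that add atoms: hydrogen peroxide, OO
Why: Tamao–Fleming oxidation of an aryl(siloxy)silane, in which hydroperoxide adds to the fluoride-activated silicon and the aryl group migrates from Si to O at the same carbon; the unactivated alkenes and the MOM acetals are inert to basic peroxide.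

Step 16
Reactants: 28 the chroman-8-ol from step 15
Product: 30 kazinol K, via chroman-4-ol triphenol 29 (not isolated)
Conditions: HCl (about 1 M in MeOH), THF co-solvent, 45 °C
Reagents that add atoms: none
Why: Acid-catalysed acetal exchange removes the three MOM groups, and the freed chroman-4-ol 29 loses water by E1 elimination through the O1-stabilised C4 benzylic cation, the classical ending of 2,2-dimethylchromene syntheses; the prenyl group has no ortho hydroxyl and the monosubstituted vinyl group is slow to protonate.

**Compound list**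

1 | 2,4-dihydroxybenzaldehyde | O=Cc1ccc(O)cc1O | starting material
2 | prenyl bromide (1-bromo-3-methylbut-2-ene) | CC(C)=CCBr | starting material
3 | 2-hydroxy-4-[(3-methylbut-2-en-1-yl)oxy]benzaldehyde | CC(C)=CCOc1ccc(C=O)c(O)c1 | intermediate
4 | 2-(methoxymethoxy)-4-[(3-methylbut-2-en-1-yl)oxy]benzaldehyde | CC(C)=CCOc1ccc(C=O)c(OCOC)c1 | intermediate
5 | 6-(methoxymethoxy)-3-(2-methylbut-3-en-2-yl)-4-oxocyclohexa-1,5-diene-1-carbaldehyde (ortho-dienone, racemic, not isolated) | O=C1C=C(OCOC)C(C=O)=CC1C(C)(C)C=C | intermediate
6 | 4-hydroxy-2-(methoxymethoxy)-5-(2-methylbut-3-en-2-yl)benzaldehyde | C=CC(C)(C)c1cc(C=O)c(OCOC)cc1O | intermediate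
7 | 2,4-bis(methoxymethoxy)-5-(2-methylbut-3-en-2-yl)benzaldehyde | C=CC(C)(C)c1cc(C=O)c(OCOC)cc1OCOC | intermediate
8 | (4-bromobut-1-yn-1-yl)trimethylsilane | C[Si](C)(C)C#CCCBr | starting material
9 | [4-(trimethylsilyl)but-3-yn-1-yl]magnesium bromide (not isolated) | C[Si](C)(C)C#CCC[Mg]Br | intermediate
10 | 1-[2,4-bis(methoxymethoxy)-5-(2-methylbut-3-en-2-yl)phenyl]-5-(trimethylsilyl)pent-4-yn-1-ol (racemic) | C=CC(C)(C)c1cc(C(O)CCC#C[Si](C)(C)C)c(OCOC)cc1OCOC | intermediate
11 | {5-[2,4-bis(methoxymethoxy)-5-(2-methylbut-3-en-2-yl)phenyl]pent-1-yn-1-yl}trimethylsilane | C=CC(C)(C)c1cc(CCCC#C[Si](C)(C)C)c(OCOC)cc1OCOC | intermediate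
12 | 1,5-bis(methoxymethoxy)-2-(2-methylbut-3-en-2-yl)-4-(pent-4-yn-1-yl)benzene | C#CCCCc1cc(C(C)(C)C=C)c(OCOC)cc1OCOC | intermediate
13 | ethynylmagnesium bromide | C#C[Mg]Br | starting material
14 | 5-methylhex-4-en-1-yne | C#CCC=C(C)C | intermediate
15 | 3-methylbutane-1,3-diol | CC(C)(O)CCO | starting material
16 | 3-hydroxy-3-methylbutanal | CC(C)(O)CC=O | intermediate
17 | (5-methylhex-4-en-1-yn-1-yl)lithium (not isolated) | [Li]C#CCC=C(C)C | intermediate
18 | 2,9-dimethyldec-8-en-5-yne-2,4-diol (racemic) | CC(C)=CCC#CC(O)CC(C)(C)O | intermediate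
19 | 4-(methoxymethoxy)-2,9-dimethyldec-8-en-5-yn-2-ol (racemic) | CC(C)=CCC#CC(OCOC)CC(C)(C)O | intermediate
20 | trichloroethylene | ClC=C(Cl)Cl | starting material
21 | potassium 4-(methoxymethoxy)-2,9-dimethyldec-8-en-5-yn-2-olate (not isolated) | CC(C)=CCC#CC(OCOC)CC(C)(C)[O-].[K+] | intermediate
22 | dichloroacetylene (not isolated) | ClC#CCl | intermediate
23 | 9-{[(E)-1,2-dichloroethenyl]oxy}-7-(methoxymethoxy)-2,9-dimethyldec-2-en-5-yne (racemic) | CC(C)=CCC#CC(OCOC)CC(C)(C)O/C(Cl)=C\Cl | intermediate
24 | 9-[(chloroethynyl)oxy]-7-(methoxymethoxy)-2,9-dimethyldec-2-en-5-yne (not isolated) | CC(C)=CCC#CC(OCOC)CC(C)(C)OC#CCl | intermediate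
25 | ({[4-(methoxymethoxy)-2,9-dimethyldec-8-en-5-yn-2-yl]oxy}ethynyl)lithium (not isolated) | CC(C)=CCC#CC(OCOC)CC(C)(C)OC#C[Li] | intermediate
26 | 1-({[4-(methoxymethoxy)-2,9-dimethyldec-8-en-5-yn-2-yl]oxy}ethynyl)-1,1,3,3,3-pentamethyldisiloxane (racemic) | CC(C)=CCC#CC(OCOC)CC(C)(C)OC#C[Si](C)(C)O[Si](C)(C)C | intermediate
27 | 1-[6-{3-[2,4-bis(methoxymethoxy)-5-(2-methylbut-3-en-2-yl)phenyl]propyl}-4-(methoxymethoxy)-2,2-dimethyl-5-(3-methylbut-2-en-1-yl)-3,4-dihydro-2H-chromen-8-yl]-1,1,3,3,3-pentamethyldisiloxane (racemic at C4) | C=CC(C)(C)c1cc(CCCc2cc([Si](C)(C)O[Si](C)(C)C)c3OC(C)(C)CC(OCOC)c3c2CC=C(C)C)c(OCOC)cc1OCOC | intermediate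
28 | 6-{3-[2,4-bis(methoxymethoxy)-5-(2-methylbut-3-en-2-yl)phenyl]propyl}-4-(methoxymethoxy)-2,2-dimethyl-5-(3-methylbut-2-en-1-yl)-3,4-dihydro-2H-chromen-8-ol (racemic at C4) | C=CC(C)(C)c1cc(CCCc2cc(O)c3OC(C)(C)CC(OCOC)c3c2CC=C(C)C)c(OCOC)cc1OCOC | intermediate
29 | 6-{3-[2,4-dihydroxy-5-(2-methylbut-3-en-2-yl)phenyl]propyl}-2,2-dimethyl-5-(3-methylbut-2-en-1-yl)-3,4-dihydro-2H-chromene-4,8-diol (racemic, not isolated) | C=CC(C)(C)c1cc(CCCc2cc(O)c3OC(C)(C)CC(O)c3c2CC=C(C)C)c(O)cc1O | intermediate
30 | kazinol K, 4-{3-[8-hydroxy-2,2-dimethyl-5-(3-methylbut-2-en-1-yl)-2H-chromen-6-yl]propyl}-6-(2-methylbut-3-en-2-yl)benzene-1,3-diol | C=CC(C)(C)c1cc(CCCc2cc(O)c3c(c2CC=C(C)C)C=CC(C)(C)O3)c(O)cc1O | target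

**Step count**

- Total step count: 16.
- Longest linear sequence: 10 steps (steps 1–7, 14, 15, 16, from 2,4-dihydroxybenzaldehyde).
- The diyne branch (steps 9–13, fed by step 8) reaches the target in 8 steps.

**Steps most likely to fail**

1. **Step 14 (cyclotrimerisation).**
   - What may go wrong: the alkynyl ether may be lost on the metal through protonation or ketene formation. The doubly capped diyne may be slow to cyclise oxidatively, so that the terminal alkyne oligomerises. The alkyne may also insert with poor regioselectivity.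
   - Fallback: the oxygen tether is given up for the known temporary boron tether between an alkynylboronate and a propargylic alcohol. Ring B is made first and the pyran ring afterwards. The fallback sets out from 13, 18 and 12.
   - Reagent 13 and chloropentamethyldisiloxane give ethynylpentamethyldisiloxane F1. Treatment with n-BuLi, B(Oi-Pr)3 and then HCl in Et2O converts it into diisopropyl [(pentamethyldisiloxanyl)ethynyl]boronate F2.
   - Ester exchange with diol 18 gives the cyclic alkynylboronate (1,3,2-dioxaborinane) F3, in which C8a–B–O–C4 links the same two alkynes as a 1,6-diyne.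
   - Cp*RuCl(cod) and 12 then give the ring B arylboronate F4. H2O2/KF/KHCO3 oxidises both the C8a–B and the C8–Si bond to the catechol diol F5.
   - Under the conditions of step 16 the C8a phenol closes the pyran ring on the tertiary carbinol carbon C2. This brings the material back to the route at 29, and from there to 30.

2. **Step 12 (dichlorovinyl ether).**
   - What may go wrong: the hindered tertiary alkoxide may add slowly to dichloroacetylene. The potassium base may isomerise the skipped enyne or the propargylic ether.
   - Fallback: potassium bases are avoided by building the alkynyl ether carbon by carbon from the alcohol oxygen. It sets out from 19.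
   - Formylation with acetic formic anhydride and pyridine gives the formate F6. Wittig-type dichloromethylenation (PPh3, CCl4, THF, 60 °C) gives the 2,2-dichlorovinyl ether F7.
   - n-BuLi (2 equiv, −78 °C) eliminates HCl and exchanges chlorine for lithium. The fallback thus comes back to the route at 25, which is silylated to 26 as in step 13.

3. **Step 16 (deprotection and dehydration in one operation).**
   - What may go wrong: the C4 cation may be captured by methanol or by the neighbouring prenyl alkene. The chromene may oligomerise under acid. The ring A phenol may cyclise onto the vinyl group during the long acid exposure that both events together need.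
   - Fallback: the two events are separated and the elimination is run in a non-nucleophilic medium. It sets out from 28.
   - Heating with catalytic camphorsulfonic acid in toluene over molecular sieves expels the C4 methoxymethoxy group and gives the chromen-8-ol bis(methoxymethyl) ether F8.
   - A short treatment with HCl in MeOH at 20 °C, conditions under which 2,2-dimethylchromenes persist, then removes the two aryl MOM groups. The fallback comes back to the route at 30.

**Further compounds**

F1 | step 14 | ethynylpentamethyldisiloxane | C#C[Si](C)(C)O[Si](C)(C)C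
F2 | step 14 | diisopropyl [(pentamethyldisiloxanyl)ethynyl]boronate | CC(C)OB(OC(C)C)C#C[Si](C)(C)O[Si](C)(C)C
F3 | step 14 | 4,4-dimethyl-6-(5-methylhex-4-en-1-yn-1-yl)-2-[(pentamethyldisiloxanyl)ethynyl]-1,3,2-dioxaborinane (racemic) | CC(C)=CCC#CC1CC(C)(C)OB(O1)C#C[Si](C)(C)O[Si](C)(C)C
F4 | step 14 | ring B arylboronate with boron on C8a bound to the C4 and C2 oxygens, disiloxanyl group on C8, prenyl on C5 and the ring A propyl chain on C6 (racemic) | C=CC(C)(C)c1cc(CCCc2cc([Si](C)(C)O[Si](C)(C)C)c3B4OC(C)(C)CC(O4)c3c2CC=C(C)C)c(OCOC)cc1OCOC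
F5 | step 14 | 5-{3-[2,4-bis(methoxymethoxy)-5-(2-methylbut-3-en-2-yl)phenyl]propyl}-3-(1,3-dihydroxy-3-methylbutyl)-4-(3-methylbut-2-en-1-yl)benzene-1,2-diol (racemic) | C=CC(C)(C)c1cc(CCCc2cc(O)c(O)c(C(O)CC(C)(C)O)c2CC=C(C)C)c(OCOC)cc1OCOC
F6 | step 12 | 4-(methoxymethoxy)-2,9-dimethyldec-8-en-5-yn-2-yl formate (racemic) | CC(C)=CCC#CC(OCOC)CC(C)(C)OC=O
F7 | step 12 | 9-[(2,2-dichloroethenyl)oxy]-7-(methoxymethoxy)-2,9-dimethyldec-2-en-5-yne (racemic) | CC(C)=CCC#CC(OCOC)CC(C)(C)OC=C(Cl)Cl
F8 | step 16 | 6-{3-[2,4-bis(methoxymethoxy)-5-(2-methylbut-3-en-2-yl)phenyl]propyl}-2,2-dimethyl-5-(3-methylbut-2-en-1-yl)-2H-chromen-8-ol | C=CC(C)(C)c1cc(CCCc2cc(O)c3c(c2CC=C(C)C)C=CC(C)(C)O3)c(OCOC)cc1OCOC
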